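**Plan**
- **Cuts.** The quinone ring (C1'=O, C2'-OH, C3'-C11H2, C4'=O, C5'-OMe, C6'-H) is first taken back to the C1'-H phenol. It is then cut at C1'–C2', C3'–C4' and C4'–C5' into a silyl ynol ether (C2'≡C3') and the vinylketene O=C4'=C1'H–C6'H=C5'H(OMe).
- **Enabling feature.** The vicinal pair C2'(O)/C3'(alkyl) is an O-polarised alkyne in disguise. It faces a four-carbon arc C4'–C1'–C6'–C5' that carries only O4' and the C5' methoxy group. A cyclobutenone ring (extra bond C4'–C1') is made and broken again in the same operation.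
- **Carbon source.** The ynol ether holds all sixteen carbons of (+)-sclareolide plus one: lactone carbon C12 becomes C3', and the homologation carbon becomes C2'.
- **Forward order.** Both carbocycles come with sclareolide. The lactone ring is opened (steps 1–2), the drimane is rearranged (step 3), the ynol ether is made (step 4), and the quinone ring is closed last (step 6). Oxidation and desilylation follow.
- **Stereochemistry.** C8 (S) and C9 (R) are set by two suprafacial 1,2-shifts (9α-H to C8, 10β-CH3 to C9) from chiral-pool centres. No later step touches them.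

Key step: step 6

Remark: the decalin is numbered as a drimane (C1–C10, C11 = CH2 link) and the quinone ring as C1'–C6'. Ter = (1R,2S)-1,2,5,5-tetramethyl-1,2,3,4,5,6,7,8-octahydronaphthalen-1-yl. Lactol 2 is taken as its anomeric mixture. The transient sp3 centres of 12 and 14 are left undefined because they vanish.

Step 1
Reactants: 1 (+)-sclareolide
Product: 2 sclareolide lactol
Conditions: DIBAL-H, CH2Cl2, −78 °C; aq Rochelle salt
Reagents that add atoms: none
Why: Partial DIBAL-H reduction of a γ-lactone stops at the aluminium hemiacetal at −78 °C, and none of the four stereocentres is touched.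

Step 2
Reactants: 2 sclareolide lactol
Product: 3 alkynol, (1R,2R,4aS,8aS)-2,5,5,8a-tetramethyl-1-(prop-2-yn-1-yl)decahydronaphthalen-2-ol
Conditions: MeC(O)C(N2)P(O)(OMe)2, K2CO3, MeOH, rt
Reagents that add atoms: dimethyl (1-diazo-2-oxopropyl)phosphonate CC(=O)C(=[N+]=[N-])P(=O)(OC)OC
Why: The Ohira–Bestmann (Seyferth–Gilbert) homologation acts on the hydroxy aldehyde that is in ring–chain equilibrium with the lactol, as is usual for lactols, and adds the carbon that becomes C2' without touching C8 or C9.

Step 3
Reactants: 3 alkynol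
Product: 4 rearranged enyne, (1R,2S)-1,2,5,5-tetramethyl-1-(prop-2-yn-1-yl)-1,2,3,4,5,6,7,8-octahydronaphthalene
Conditions: BF3·OEt2, CH2Cl2, −50 → −5 °C; aq NaHCO3
Reagents that add atoms: none
Why: Ionisation of the tertiary C8 alcohol starts the Wagner–Meerwein cascade known for 11-aryl drimanes (suprafacial shift of 9α-H to C8, then of the 10β-methyl to C9, then loss of H-5 to the tetrasubstituted C5=C10 alkene), so C8 (β-methyl, S) and C9 (β-methyl, R) are set stereospecifically by the vanishing centres C9 and C10, and the propargyl group has neither a lone pair nor a workable ring size to intercept the cations.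

Step 4
Reactants: 4 rearranged enyne
Product: 7 silyl ynol ether TerCH2–C≡C–OSi(iPr)3, via lithium acetylide 5 (not isolated), via lithium ynolate 6 (not isolated)
Conditions: n-BuLi, THF, −78 °C; t-BuOOLi (from t-BuOOH, LiHMDS), −78 → 0 °C; TIPSOTf, −78 → 0 °C
Reagents that add atoms: tert-butyl hydroperoxide CC(C)(C)OO (the O atom); triisopropylsilyl triflate CC(C)[Si](OS(=O)(=O)C(F)(F)F)(C(C)C)C(C)C; n-butyllithium [Li]CCCC (Li of 5 and 6 only)
Why: Oxygen transfer from lithium tert-butyl peroxide to a lithium acetylide gives the ynolate, which the bulky silyl triflate traps on oxygen rather than carbon; this is a standard route from 1-alkynes to silyl ynol ethers, and the isolated tetrasubstituted alkene is inert to it.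

Step 5
Reactants: 8 (E)-4-methoxybut-3-en-2-one
Product: 10 (E)-1-diazo-4-methoxybut-3-en-2-one, via trifluoroacetyl ketone 9 (not isolated)
Conditions: LiHMDS, THF, −78 °C; CF3CO2CH2CF3; 5% aq HCl wash; then p-ABSA, Et3N, H2O, MeCN, rt
Reagents that add atoms: 4-acetamidobenzenesulfonyl azide CC(=O)Nc1ccc(cc1)S(=O)(=O)N=[N+]=[N-] (N2); 2,2,2-trifluoroethyl trifluoroacetate O=C(OCC(F)(F)F)C(F)(F)F (CF3CO of 9 only)
Why: In this detrifluoroacetylative (Regitz-type) diazo transfer the kinetic methyl-side enolate is activated as its trifluoroacetyl derivative, which takes N2 from the sulfonyl azide and sheds the activating group, a method suited to enones that do not tolerate diazomethane.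

Step 6
Reactants: 7 silyl ynol ether; 10 (E)-1-diazo-4-methoxybut-3-en-2-one
Product: 15 phenol, 6-methoxy-2-(TerCH2)-3-(triisopropylsilyloxy)phenol, via vinylketene 11 (not isolated), via vinylcyclobutenone 12 (not isolated), via dienylketene 13 (not isolated), via cyclohexadienone 14 (not isolated)
Conditions: hν (254 nm, Vycor), ClCH2CH2Cl, rt, 10 added in portions; then 80 °C
Reagents that add atoms: none
Why: Light expels N2 from 10 and the Wolff shift of the methoxyvinyl group gives vinylketene 11, which adds across ynol ether 7 in a [2+2] cycloaddition to cyclobutenone 12; 4π electrocyclic opening of 12 (thermal or light-driven) breaks the temporary C4'–C1' bond to give dienylketene 13, 6π electrocyclisation makes C4'–C5' (dienone 14), and enolisation gives phenol 15. The closest known reaction type is the Danheiser benzannulation in its diazo ketone variant with trialkylsilyloxyalkynes. The four-membered helper ring closes by ketene–alkyne [2+2] (bonds C3'–C4' and C2'–C1'), and the six-membered ring closes by disrotatory 6π closure of the dienylketene isomer that holds the ketene and the methoxyvinyl group cis on C2'=C1'; because the opening of 12 is reversible, the unproductive isomer is recycled. No stereocentre of the target is formed: the sp3 carbons C1' in 12 and C5' in 14 are transient and vanish on aromatisation, so light-induced E/Z scrambling of the methoxyvinyl unit is funnelled into one product, and C8 and C9 are spectators. The step needs regio- and chemoselectivity: oxygen polarises the alkyne so that its nucleophilic carbon C3' (bearing C11H2) bonds to the ketene carbonyl carbon C4', which places OSi at C2' next to the alkyl group and the methoxy carbon C5' next to C4'–OH, exactly the 2-hydroxy-5-methoxy-3-alkyl pattern. The linear alkyne holds the quaternary C9 away from the reacting carbons, and the unactivated tetrasubstituted C5=C10 alkene is not a ketenophile.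

Step 7
Reactants: 15 phenol
Product: 16 silyloxyquinone, 5-methoxy-3-(TerCH2)-2-(triisopropylsilyloxy)-1,4-benzoquinone
Conditions: O2 (1 atm), salcomine (cat.), DMF, rt
Reagents that add atoms: dioxygen O=O
Why: Cobalt–salen-catalysed aerobic oxidation of a 2,3,6-trisubstituted phenol with a free para position gives the p-quinone, and the silyl group kept on O2' blocks the competing oxidative demethylation across the para pair O2'/C5'-OMe.

Step 8
Reactants: 16 silyloxyquinone
Product: 17 target quinone
Conditions: TBAF, AcOH (1:1), THF, 0 °C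
Reagents that add atoms: none
Why: Buffered fluoride cleaves the very labile silyl vinylogous ester under near-neutral conditions, so the C5=C10 alkene is not protonated (which would let O2' close a chroman ring on C10) and the C5' methoxy group is not exchanged.

**Compound list**
1 | (+)-sclareolide, (3aR,5aS,9aS,9bR)-3a,6,6,9a-tetramethyldecahydronaphtho[2,1-b]furan-2(1H)-one | CC1(C)CCC[C@@]2(C)[C@H]1CC[C@@]3(C)OC(=O)C[C@H]23 | starting material
2 | sclareolide lactol (anomeric mixture) | CC1(C)CCC[C@@]2(C)[C@H]1CC[C@@]3(C)OC(O)C[C@H]23 | intermediate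
3 | (1R,2R,4aS,8aS)-2,5,5,8a-tetramethyl-1-(prop-2-yn-1-yl)decahydronaphthalen-2-ol | CC1(C)CCC[C@@]2(C)[C@H]1CC[C@@](C)(O)[C@@H]2CC#C | intermediate
4 | (1R,2S)-1,2,5,5-tetramethyl-1-(prop-2-yn-1-yl)-1,2,3,4,5,6,7,8-octahydronaphthalene | C#CC[C@@]1(C)C2=C(CC[C@@H]1C)C(C)(C)CCC2 | intermediate
5 | lithium acetylide of 4 | [Li]C#CC[C@@]1(C)C2=C(CC[C@@H]1C)C(C)(C)CCC2 | intermediate
6 | lithium ynolate TerCH2–C≡C–OLi | [Li]OC#CC[C@@]1(C)C2=C(CC[C@@H]1C)C(C)(C)CCC2 | intermediate
7 | triisopropyl{[3-Ter-prop-1-yn-1-yl]oxy}silane | CC(C)[Si](OC#CC[C@@]1(C)C2=C(CC[C@@H]1C)C(C)(C)CCC2)(C(C)C)C(C)C | intermediate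
8 | (E)-4-methoxybut-3-en-2-one | CO/C=C/C(C)=O | starting material
9 | (E)-1,1,1-trifluoro-6-methoxyhex-5-ene-2,4-dione | CO/C=C/C(=O)CC(=O)C(F)(F)F | intermediate
10 | (E)-1-diazo-4-methoxybut-3-en-2-one | CO/C=C/C(=O)C=[N+]=[N-] | intermediate
11 | (E)-4-methoxybuta-1,3-dien-1-one (vinylketene) | CO/C=C/C=C=O | intermediate
12 | 4-[(E)-2-methoxyethenyl]-2-(TerCH2)-3-(triisopropylsilyloxy)cyclobut-2-en-1-one | CO/C=C/C1C(=O)C(C[C@@]2(C)C3=C(CC[C@@H]2C)C(C)(C)CCC3)=C1O[Si](C(C)C)(C(C)C)C(C)C | intermediate
13 | 6-methoxy-2-(TerCH2)-3-(triisopropylsilyloxy)hexa-1,3,5-trien-1-one (ketene and methoxyvinyl cis) | CO/C=C/C=C(/O[Si](C(C)C)(C(C)C)C(C)C)C(C[C@@]1(C)C2=C(CC[C@@H]1C)C(C)(C)CCC2)=C=O | intermediate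
14 | 6-methoxy-2-(TerCH2)-3-(triisopropylsilyloxy)cyclohexa-2,4-dien-1-one | COC1C=CC(O[Si](C(C)C)(C(C)C)C(C)C)=C(C[C@@]2(C)C3=C(CC[C@@H]2C)C(C)(C)CCC3)C1=O | intermediate
15 | 6-methoxy-2-(TerCH2)-3-(triisopropylsilyloxy)phenol | COc1ccc(O[Si](C(C)C)(C(C)C)C(C)C)c(C[C@@]2(C)C3=C(CC[C@@H]2C)C(C)(C)CCC3)c1O | intermediate
16 | 5-methoxy-3-(TerCH2)-2-(triisopropylsilyloxy)cyclohexa-2,5-diene-1,4-dione | COC1=CC(=O)C(O[Si](C(C)C)(C(C)C)C(C)C)=C(C[C@@]2(C)C3=C(CC[C@@H]2C)C(C)(C)CCC3)C1=O | intermediate
17 | 2-hydroxy-5-methoxy-3-{[(1R,2S)-1,2,5,5-tetramethyl-1,2,3,4,5,6,7,8-octahydronaphthalen-1-yl]methyl}cyclohexa-2,5-diene-1,4-dione | COC1=CC(=O)C(O)=C(C[C@@]2(C)C3=C(CC[C@@H]2C)C(C)(C)CCC3)C1=O | target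

Total steps: 8. Longest linear sequence: 7 (steps 1–4, 6–8).

**Steps most likely to fail**

**Step 3.**
- *What may go wrong:* the cation cascade may stall at plain dehydration to drimene isomers, or run on past C10 by further hydride and methyl shifts, because the propargyl group lacks the aryl ring of the established substrates.
- *Fallback (sets out from 3, returns at 15):* the rearrangement is postponed until C11 carries the arene.
  - Dehydration of 3 (SOCl2, pyridine, CH2Cl2, −78 → 0 °C) should give the exocyclic-alkene enyne F1. Endocyclic isomers are carried along, since all give the same C8 cation later.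
  - The protocol of step 4 converts it into the drimenyl silyl ynol ether F2.
  - The benzannulation of step 6 with 10 converts that into the drimenylmethyl phenol F3.
  - Ac2O, pyridine and DMAP mask the free phenol as the aryl acetate F4, so that it cannot close a chroman on C8 or C10.
  - BF3·OEt2 (CH2Cl2, −50 → −5 °C) should then give the rearranged aryl acetate F5, and K2CO3/MeOH frees 15.

**Step 6.**
- *What may go wrong:* capture of the short-lived, donor-substituted vinylketene by the electron-rich alkyne may be slower than ketene self-reaction, acylation of the product phenol, or photodegradation.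
- *Fallback (sets out from 7, returns at 17):* the methoxy group is left out of the ring-forming event and added afterwards.
  - Heating 7 with cyclobut-2-en-1-one (toluene, 80 → 110 °C, the purely thermal form of the benzannulation) should give the methoxy-free phenol F6.
  - O2/salcomine in DMF gives the silyloxyquinone F7.
  - TBAF/AcOH gives the hydroxyquinone F8.
  - MeOH, ZnCl2 and air at rt add methanol 1,4 with reoxidation. O2' deactivates C4'=O as a vinylogous acid, so the C1'=O enone accepts methanol at C5', giving 17.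

**Step 5.**
- *What may go wrong:* the trifluoroacetyl ketone may cyclise onto the β-methoxyenone with loss of methanol before diazo transfer, or the β-methoxy group may be lost by addition–elimination.
- *Fallback (sets out from 8, returns at 10):* no 1,3-diketone is involved.
  - TMSCl, Et3N and ZnCl2 (cat.) convert 8 into the silyl dienol ether F9.
  - NBS (THF, −78 °C) brominates its terminal CH2 to give the bromo ketone F10.
  - N,N'-ditosylhydrazine with DBU (THF, 0 °C) converts the bromo ketone into 10.

**Further compounds**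
F1 | step 3 | exocyclic-alkene enyne, 5,5,8a-trimethyl-2-methylidene-1-(prop-2-yn-1-yl)decahydronaphthalene with the sclareolide configuration (5α-H, 9α-H, 10β-CH3) | CC1(C)CCC[C@@]2(C)[C@H]1CCC(=C)[C@@H]2CC#C
F2 | step 3 | drimenyl silyl ynol ether | CC1(C)CCC[C@@]2(C)[C@H]1CCC(=C)[C@@H]2CC#CO[Si](C(C)C)(C(C)C)C(C)C
F3 | step 3 | drimenylmethyl phenol | CC1(C)CCC[C@@]2(C)[C@H]1CCC(=C)[C@@H]2Cc1c(O)c(OC)ccc1O[Si](C(C)C)(C(C)C)C(C)C
F4 | step 3 | drimenylmethyl aryl acetate | CC1(C)CCC[C@@]2(C)[C@H]1CCC(=C)[C@@H]2Cc1c(OC(C)=O)c(OC)ccc1O[Si](C(C)C)(C(C)C)C(C)C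
F5 | step 3 | rearranged aryl acetate (acetate of 15) | COc1ccc(O[Si](C(C)C)(C(C)C)C(C)C)c(C[C@@]2(C)C3=C(CC[C@@H]2C)C(C)(C)CCC3)c1OC(C)=O
F6 | step 6 | 2-(TerCH2)-3-(triisopropylsilyloxy)phenol | Oc1cccc(O[Si](C(C)C)(C(C)C)C(C)C)c1C[C@@]2(C)C3=C(CC[C@@H]2C)C(C)(C)CCC3
F7 | step 6 | 3-(TerCH2)-2-(triisopropylsilyloxy)-1,4-benzoquinone | O=C1C=CC(=O)C(O[Si](C(C)C)(C(C)C)C(C)C)=C1C[C@@]2(C)C3=C(CC[C@@H]2C)C(C)(C)CCC3
F8 | step 6 | 2-hydroxy-3-(TerCH2)-1,4-benzoquinone | O=C1C=CC(=O)C(O)=C1C[C@@]2(C)C3=C(CC[C@@H]2C)C(C)(C)CCC3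
F9 | step 5 | (E)-1-methoxy-3-(trimethylsilyloxy)buta-1,3-diene | CO/C=C/C(=C)O[Si](C)(C)C
F10 | step 5 | (E)-1-bromo-4-methoxybut-3-en-2-one | CO/C=C/C(=O)CBr
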